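**Strategy.** Everything rests on closing ring B (C1–C8–C7–C6–C5–C9) of the bicyclo[3.3.1]nonane at C5–C6. The key step exploits that C5 is the only enolisable carbon next to the C9 ketone and lies 1,3 across ring A (C1–C2–C3–C4–C5–C9) from quaternary C1: the enolate of C5, already bearing the (S)-lavandulyl chain, attacks the CH2 terminus of a π-allylpalladium unit generated from a vinyl epoxide on the C8 arm of C1. One operation forms the quaternary bridgehead, the bicycle and an exocyclic C7 alkene, later reduced from the exo face to the 7-endo prenyl. The precursor is a monocyclic 2,2,6-trisubstituted cyclohexanone, its C1 set by CBS desymmetrisation of a Claisen-derived 1,3-dione.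

Key step: step 14

Remark: the bicyclo[3.3.1]nonane numbering of the target (C1 prenyl bridgehead, C5 lavandulyl bridgehead, C8 CMe2, C9 bridging ketone) is used for all intermediates; 9–11 and 19–21 are carried as epimer mixtures at the oxirane carbon and 20 also at C5, centres that step 14 erases.

**Step 1**
Reactants: 1 diethyl 2-(propan-2-ylidene)propanedioate
Product: 2 2-(propan-2-ylidene)propane-1,3-diol
Conditions: i-Bu2AlH (4.4 equiv), CH2Cl2, −78 → 0 °C
Reagents that add atoms: none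
Why: 1,2-reduction of both conjugated esters by the aluminium hydride should give the bis-allylic diol without touching the tetrasubstituted alkene.

**Step 2**
Reactants: 2 2-(propan-2-ylidene)propane-1,3-diol
Product: 3 2-(hydroxymethyl)-3-methylbut-2-enal
Conditions: MnO2 (activated), CH2Cl2, 25 °C
Reagents that add atoms: none
Why: allylic oxidation with MnO2 should stop at the mono-aldehyde because the second hydroxyl is then allylic to an electron-poor enal alkene.

**Step 3**
Reactants: 4 cyclohexane-1,3-dione; 5 1-bromo-3-methylbut-2-ene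
Product: 6 2-(3-methylbut-2-en-1-yl)cyclohexane-1,3-dione
Conditions: KOH, H2O, 25 °C
Reagents that add atoms: none
Why: C-alkylation of the 1,3-dione enolate with an allylic bromide in water, where hydrogen bonding to the enolate oxygens favours attack through carbon.

**Step 4**
Reactants: 6 2-(3-methylbut-2-en-1-yl)cyclohexane-1,3-dione; 3 2-(hydroxymethyl)-3-methylbut-2-enal
Product: 7 3-methyl-2-({[2-(3-methylbut-2-en-1-yl)-3-oxocyclohex-1-en-1-yl]oxy}methyl)but-2-enal
Conditions: PPh3, DIAD, THF, 0 → 25 °C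
Reagents that add atoms: none
Why: Mitsunobu reaction in which the acidic enol of the dione is O-alkylated by the activated primary allylic alcohol, giving the allyl vinylogous ester needed for the rearrangement.

**Step 5**
Reactants: 7 3-methyl-2-({[2-(3-methylbut-2-en-1-yl)-3-oxocyclohex-1-en-1-yl]oxy}methyl)but-2-enal
Product: 8 3-methyl-2-methylidene-3-[1-(3-methylbut-2-en-1-yl)-2,6-dioxocyclohexyl]butanal
Conditions: toluene, 130 °C (sealed tube)
Reagents that add atoms: none
Why: Claisen rearrangement of the allyl enol ether should transfer the allyl unit through its CMe2 terminus to C1, forming the C1–C8 bond between two fully substituted carbons; C1 is not yet a stereocentre because the 1,3-dione is symmetric.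

**Step 6**
Reactants: 8 3-methyl-2-methylidene-3-[1-(3-methylbut-2-en-1-yl)-2,6-dioxocyclohexyl]butanal
Product: 9 2-[2-methyl-3-(oxiran-2-yl)but-3-en-2-yl]-2-(3-methylbut-2-en-1-yl)cyclohexane-1,3-dione
Conditions: Me3S+ I−, KN(SiMe3)2, THF, −78 → 0 °C
Reagents that add atoms: trimethylsulfonium iodide, C[S+](C)C.[I-]
Why: Corey–Chaykovsky epoxidation, the sulfonium methylide adding 1,2 to the aldehyde far faster than to the hindered ketones; the new oxirane centre is uncontrolled and is erased in step 14.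

**Step 7**
Reactants: 9 2-[2-methyl-3-(oxiran-2-yl)but-3-en-2-yl]-2-(3-methylbut-2-en-1-yl)cyclohexane-1,3-dione
Product: 10 (2S,3S)-3-hydroxy-2-[2-methyl-3-(oxiran-2-yl)but-3-en-2-yl]-2-(3-methylbut-2-en-1-yl)cyclohexan-1-one
Conditions: (R)-2-methyl-CBS-oxazaborolidine (20 mol %), catecholborane, toluene, −78 °C
Reagents that add atoms: none
Why: CBS desymmetrising reduction of a prochiral 2,2-disubstituted 1,3-dione: the (R)-catalyst should give the S carbinol with the quaternary carbon as the large group, and since hydride is expected to enter anti to the tertiary alkyl arm only one of the two enantiotopic carbonyls satisfies both demands, which makes C1 a defined stereocentre.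

**Step 8**
Reactants: 10 (2S,3S)-3-hydroxy-2-[2-methyl-3-(oxiran-2-yl)but-3-en-2-yl]-2-(3-methylbut-2-en-1-yl)cyclohexan-1-one
Product: 11 (2S,3S)-2-[2-methyl-3-(oxiran-2-yl)but-3-en-2-yl]-2-(3-methylbut-2-en-1-yl)-3-[(triethylsilyl)oxy]cyclohexan-1-one
Conditions: Et3SiCl, imidazole, DMF, 0 → 25 °C
Reagents that add atoms: chlorotriethylsilane, CC[Si](Cl)(CC)CC
Why: silyl ether formation masks the C2 carbinol, so that later bases can enolise only towards C5 and neither O-allylation nor retro-aldol cleavage can occur.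

**Step 9**
Reactants: 12 (4R)-4-benzyl-1,3-oxazolidin-2-one; 13 3-methylbut-2-enoyl chloride
Product: 14 (4R)-4-benzyl-3-(3-methylbut-2-enoyl)-1,3-oxazolidin-2-one
Conditions: n-BuLi, THF, −78 → 0 °C
Reagents that add atoms: none
Why: N-acylation of the lithiated oxazolidinone with the acid chloride.

**Step 10**
Reactants: 14 (4R)-4-benzyl-3-(3-methylbut-2-enoyl)-1,3-oxazolidin-2-one; 5 1-bromo-3-methylbut-2-ene
Product: 16 (4R)-4-benzyl-3-[(2R)-5-methyl-2-(prop-1-en-2-yl)hex-4-enoyl]-1,3-oxazolidin-2-one, via sodium dienolate 15 (not isolated)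
Conditions: NaN(SiMe3)2, THF, −78 °C; then 5, −78 → −30 °C
Reagents that add atoms: none
Why: Evans alkylation of the chelated Z dienolate formed by γ-deprotonation; α-attack of the allylic bromide anti to the benzyl group should set the lavandulyl stereocentre as 2R.

**Step 11**
Reactants: 16 (4R)-4-benzyl-3-[(2R)-5-methyl-2-(prop-1-en-2-yl)hex-4-enoyl]-1,3-oxazolidin-2-one
Product: 17 (2R)-5-methyl-2-(prop-1-en-2-yl)hex-4-en-1-ol
Conditions: LiBH4, Et2O, H2O (1 equiv), 0 °C
Reagents that add atoms: none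
Why: reductive cleavage of the N-acyl oxazolidinone to the primary alcohol ((R)-lavandulol) without epimerisation, the auxiliary being released.

**Step 12**
Reactants: 17 (2R)-5-methyl-2-(prop-1-en-2-yl)hex-4-en-1-ol
Product: 18 (2R)-5-methyl-2-(prop-1-en-2-yl)hex-4-en-1-yl trifluoromethanesulfonate
Conditions: Tf2O, 2,6-lutidine, CH2Cl2, −78 °C (cold solution used at once)
Reagents that add atoms: trifluoromethanesulfonic anhydride, O=S(=O)(OS(=O)(=O)C(F)(F)F)C(F)(F)F
Why: sulfonylation of the primary alcohol gives an electrophile reactive enough to alkylate a hindered enolate at low temperature despite its β-branch.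

**Step 13**
Reactants: 11 (2S,3S)-2-[2-methyl-3-(oxiran-2-yl)but-3-en-2-yl]-2-(3-methylbut-2-en-1-yl)-3-[(triethylsilyl)oxy]cyclohexan-1-one; 18 (2R)-5-methyl-2-(prop-1-en-2-yl)hex-4-en-1-yl trifluoromethanesulfonate
Product: 20 (2S,3S)-2-[2-methyl-3-(oxiran-2-yl)but-3-en-2-yl]-2-(3-methylbut-2-en-1-yl)-6-[(2S)-5-methyl-2-(prop-1-en-2-yl)hex-4-en-1-yl]-3-[(triethylsilyl)oxy]cyclohexan-1-one, via lithium enolate 19 (not isolated)
Conditions: LiN(i-Pr)2, THF, −78 °C; then 18, −78 → −40 °C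
Reagents that add atoms: none
Why: alkylation of the only possible ketone enolate (C5) with a primary triflate, fast enough at low temperature to outrun attack of the enolate on its own vinyl epoxide; the new C5 centre forms as an epimer mixture that the next step erases.

**Step 14**
Reactants: 20 (2S,3S)-2-[2-methyl-3-(oxiran-2-yl)but-3-en-2-yl]-2-(3-methylbut-2-en-1-yl)-6-[(2S)-5-methyl-2-(prop-1-en-2-yl)hex-4-en-1-yl]-3-[(triethylsilyl)oxy]cyclohexan-1-one
Product: 22 (1S,2S,5R)-7-(2-hydroxyethylidene)-8,8-dimethyl-1-(3-methylbut-2-en-1-yl)-5-[(2S)-5-methyl-2-(prop-1-en-2-yl)hex-4-en-1-yl]-2-[(triethylsilyl)oxy]bicyclo[3.3.1]nonan-9-one, via potassium enolate 21 (not isolated)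
Conditions: KN(SiMe3)2, THF, −78 °C; then Pd(PPh3)4 (5 mol %), −78 → 25 °C
Reagents that add atoms: none
Why: KN(SiMe3)2 removes the only enolisable proton (C5–H, since C1 is quaternary and C2 is a silyl-protected carbinol) to give enolate 21, zerovalent palladium then ionises the vinyl epoxide to a π-allylpalladium alkoxide centred on C7, and the enolate carbon attacks the unsubstituted CH2 terminus on the face opposite to palladium, forming C5–C6. The closest known reaction types are the intramolecular Tsuji–Trost alkylation of ketone enolates with vinyl epoxides and the α,α′-annulation of cyclohexanones with 2-substituted allyl electrophiles to bicyclo[3.3.1]nonan-9-ones. Ring B (C9–C1–C8–C7–C6–C5) closes in a 6-(enolendo)-exo mode in which the allyl centre C7 becomes a ring atom and the other allyl terminus stays exocyclic as the C7=CH–CH2OH alkene. The new quaternary stereocentre C5 is controlled by C1: the three-carbon arm on C1 can reach only the enolate face syn to itself (axial attack on ring A), so the bridge is 1,3-diaxial and C5 is R. The step needs C- over O-allylation and attack at the CH2 terminus instead of the CH(CH2O−) terminus; the first should follow from outer-sphere attack of the enolate carbon on the soft π-allyl unit, the second from the lower substitution of C6 and its distance from the alkoxide, and the site of enolisation is fixed by the C2 silyl ether.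

**Step 15**
Reactants: 22 (1S,2S,5R)-7-(2-hydroxyethylidene)-8,8-dimethyl-1-(3-methylbut-2-en-1-yl)-5-[(2S)-5-methyl-2-(prop-1-en-2-yl)hex-4-en-1-yl]-2-[(triethylsilyl)oxy]bicyclo[3.3.1]nonan-9-one
Product: 23 (1S,2S,5R)-2-hydroxy-7-(2-hydroxyethylidene)-8,8-dimethyl-1-(3-methylbut-2-en-1-yl)-5-[(2S)-5-methyl-2-(prop-1-en-2-yl)hex-4-en-1-yl]bicyclo[3.3.1]nonan-9-one
Conditions: HF·pyridine, pyridine, THF, 0 °C
Reagents that add atoms: none
Why: desilylation under non-basic conditions, chosen so that no alkoxide forms that could cleave the β-hydroxy ketone by retro-aldol reaction.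

**Step 16**
Reactants: 23 (1S,2S,5R)-2-hydroxy-7-(2-hydroxyethylidene)-8,8-dimethyl-1-(3-methylbut-2-en-1-yl)-5-[(2S)-5-methyl-2-(prop-1-en-2-yl)hex-4-en-1-yl]bicyclo[3.3.1]nonan-9-one
Product: 24 2-[(1S,5R)-8,8-dimethyl-1-(3-methylbut-2-en-1-yl)-5-[(2S)-5-methyl-2-(prop-1-en-2-yl)hex-4-en-1-yl]-2,9-dioxobicyclo[3.3.1]nonan-7-ylidene]acetaldehyde
Conditions: Dess–Martin periodinane, CH2Cl2, 25 °C
Reagents that add atoms: none
Why: one periodinane oxidation converts the C2 carbinol into the ketone and the primary allylic alcohol into the exocyclic enal under neutral conditions that spare the alkenes.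

**Step 17**
Reactants: 24 2-[(1S,5R)-8,8-dimethyl-1-(3-methylbut-2-en-1-yl)-5-[(2S)-5-methyl-2-(prop-1-en-2-yl)hex-4-en-1-yl]-2,9-dioxobicyclo[3.3.1]nonan-7-ylidene]acetaldehyde
Product: 25 2-[(1S,5R,7S)-8,8-dimethyl-1-(3-methylbut-2-en-1-yl)-5-[(2S)-5-methyl-2-(prop-1-en-2-yl)hex-4-en-1-yl]-2,9-dioxobicyclo[3.3.1]nonan-7-yl]acetaldehyde
Conditions: [(Ph3P)CuH]6, toluene, H2O, 25 °C
Reagents that add atoms: none
Why: chemoselective 1,4-reduction of the enal by the copper hydride; hydride should reach C7 from the open exo face, the endo face being shielded by C3 and C4 of ring A, which places the side chain endo (7S here, 7R after step 18).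

**Step 18**
Reactants: 25 2-[(1S,5R,7S)-8,8-dimethyl-1-(3-methylbut-2-en-1-yl)-5-[(2S)-5-methyl-2-(prop-1-en-2-yl)hex-4-en-1-yl]-2,9-dioxobicyclo[3.3.1]nonan-7-yl]acetaldehyde
Product: 26 (1S,5R,7R)-8,8-dimethyl-1,7-bis(3-methylbut-2-en-1-yl)-5-[(2S)-5-methyl-2-(prop-1-en-2-yl)hex-4-en-1-yl]bicyclo[3.3.1]nonane-2,9-dione
Conditions: i-PrPPh3+ I−, n-BuLi, THF, 0 °C; then 25, −78 → 0 °C
Reagents that add atoms: isopropyltriphenylphosphonium iodide, CC(C)[P+](c1ccccc1)(c1ccccc1)c1ccccc1.[I-]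
Why: Wittig olefination of the aldehyde, far more reactive than the two hindered ketones next to quaternary carbons, completes the 7-endo prenyl group.

**Step 19**
Reactants: 26 (1S,5R,7R)-8,8-dimethyl-1,7-bis(3-methylbut-2-en-1-yl)-5-[(2S)-5-methyl-2-(prop-1-en-2-yl)hex-4-en-1-yl]bicyclo[3.3.1]nonane-2,9-dione
Product: 28 (1S,5R,7R)-8,8-dimethyl-1,7-bis(3-methylbut-2-en-1-yl)-5-[(2S)-5-methyl-2-(prop-1-en-2-yl)hex-4-en-1-yl]bicyclo[3.3.1]non-3-ene-2,9-dione, via lithium enolate 27 (not isolated)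
Conditions: LiN(i-Pr)2, THF, −78 °C; then PhS(Cl)=N-t-Bu, −78 °C
Reagents that add atoms: none
Why: Mukaiyama dehydrogenation with the sulfinimidoyl chloride; C3 is the only enolisable position (C1 and C5 are quaternary), so the C3=C4 enone should form with defined regiochemistry.

**Step 20**
Reactants: 28 (1S,5R,7R)-8,8-dimethyl-1,7-bis(3-methylbut-2-en-1-yl)-5-[(2S)-5-methyl-2-(prop-1-en-2-yl)hex-4-en-1-yl]bicyclo[3.3.1]non-3-ene-2,9-dione
Product: 29 (1S,5R,7R)-4-hydroxy-8,8-dimethyl-1,7-bis(3-methylbut-2-en-1-yl)-5-[(2S)-5-methyl-2-(prop-1-en-2-yl)hex-4-en-1-yl]bicyclo[3.3.1]non-3-ene-2,9-dione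
Conditions: Na2PdCl4 (20 mol %), t-BuOOH, AcOH–H2O, 50 °C
Reagents that add atoms: tert-butyl hydroperoxide, CC(C)(C)OO
Why: Wacker-type oxidation of an α,β-unsaturated ketone, peroxypalladation at the β-carbon C4 giving the enolised 1,3-diketone, while tri- and 1,1-disubstituted alkenes are poor substrates for divalent palladium.

**Step 21**
Reactants: 29 (1S,5R,7R)-4-hydroxy-8,8-dimethyl-1,7-bis(3-methylbut-2-en-1-yl)-5-[(2S)-5-methyl-2-(prop-1-en-2-yl)hex-4-en-1-yl]bicyclo[3.3.1]non-3-ene-2,9-dione; 30 3-acetoxybenzoic acid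
Product: 32 (1R,5R,7R)-4-hydroxy-3-(3-hydroxybenzoyl)-8,8-dimethyl-1,7-bis(3-methylbut-2-en-1-yl)-5-[(2S)-5-methyl-2-(prop-1-en-2-yl)hex-4-en-1-yl]bicyclo[3.3.1]non-3-ene-2,9-dione, via aryl acetate 31 (not isolated)
Conditions: DCC, DMAP, CH2Cl2, 25 °C; then K2CO3, MeOH, 0 °C
Reagents that add atoms: none
Why: carbodiimide O-acylation of the cyclic 1,3-dione followed by DMAP-mediated O-to-C acyl shift should place the aroyl group on C3, and mild methanolysis then frees the phenol without acid that could cyclise a prenyl group onto the enol.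

**Compound list**

1 | diethyl 2-(propan-2-ylidene)propanedioate | CCOC(=O)C(=C(C)C)C(=O)OCC | starting material
2 | 2-(propan-2-ylidene)propane-1,3-diol | CC(C)=C(CO)CO | intermediate
3 | 2-(hydroxymethyl)-3-methylbut-2-enal | CC(C)=C(CO)C=O | intermediate
4 | cyclohexane-1,3-dione | O=C1CCCC(=O)C1 | starting material
5 | 1-bromo-3-methylbut-2-ene (prenyl bromide) | CC(C)=CCBr | starting material
6 | 2-(3-methylbut-2-en-1-yl)cyclohexane-1,3-dione | CC(C)=CCC1C(=O)CCCC1=O | intermediate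
7 | 3-methyl-2-({[2-(3-methylbut-2-en-1-yl)-3-oxocyclohex-1-en-1-yl]oxy}methyl)but-2-enal | CC(C)=CCC1=C(OCC(C=O)=C(C)C)CCCC1=O | intermediate
8 | 3-methyl-2-methylidene-3-[1-(3-methylbut-2-en-1-yl)-2,6-dioxocyclohexyl]butanal | CC(C)=CCC1(C(C)(C)C(=C)C=O)C(=O)CCCC1=O | intermediate
9 | 2-[2-methyl-3-(oxiran-2-yl)but-3-en-2-yl]-2-(3-methylbut-2-en-1-yl)cyclohexane-1,3-dione (racemic at the oxirane carbon) | CC(C)=CCC1(C(C)(C)C(=C)C2CO2)C(=O)CCCC1=O | intermediate
10 | (2S,3S)-3-hydroxy-2-[2-methyl-3-(oxiran-2-yl)but-3-en-2-yl]-2-(3-methylbut-2-en-1-yl)cyclohexan-1-one (both oxirane epimers) | O=C1CCC[C@H](O)[C@]1(CC=C(C)C)C(C)(C)C(=C)C2CO2 | intermediate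
11 | (2S,3S)-2-[2-methyl-3-(oxiran-2-yl)but-3-en-2-yl]-2-(3-methylbut-2-en-1-yl)-3-[(triethylsilyl)oxy]cyclohexan-1-one | O=C1CCC[C@H](O[Si](CC)(CC)CC)[C@]1(CC=C(C)C)C(C)(C)C(=C)C2CO2 | intermediate
12 | (4R)-4-benzyl-1,3-oxazolidin-2-one | O=C1N[C@H](Cc2ccccc2)CO1 | starting material
13 | 3-methylbut-2-enoyl chloride | CC(C)=CC(Cl)=O | starting material
14 | (4R)-4-benzyl-3-(3-methylbut-2-enoyl)-1,3-oxazolidin-2-one | CC(C)=CC(=O)N1[C@H](Cc2ccccc2)COC1=O | intermediate
15 | sodium dienolate of 14 | C=C(C)C=C([O-])N1[C@H](Cc2ccccc2)COC1=O.[Na+] | intermediate (not isolated)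
16 | (4R)-4-benzyl-3-[(2R)-5-methyl-2-(prop-1-en-2-yl)hex-4-enoyl]-1,3-oxazolidin-2-one | C=C(C)[C@@H](CC=C(C)C)C(=O)N1[C@H](Cc2ccccc2)COC1=O | intermediate
17 | (2R)-5-methyl-2-(prop-1-en-2-yl)hex-4-en-1-ol ((R)-lavandulol) | C=C(C)[C@@H](CC=C(C)C)CO | intermediate
18 | (2R)-5-methyl-2-(prop-1-en-2-yl)hex-4-en-1-yl trifluoromethanesulfonate | C=C(C)[C@@H](CC=C(C)C)COS(=O)(=O)C(F)(F)F | intermediate
19 | lithium enolate of 11 (C5=C9) | [Li+].[O-]C1=CCC[C@H](O[Si](CC)(CC)CC)[C@]1(CC=C(C)C)C(C)(C)C(=C)C2CO2 | intermediate (not isolated)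
20 | (2S,3S)-2-[2-methyl-3-(oxiran-2-yl)but-3-en-2-yl]-2-(3-methylbut-2-en-1-yl)-6-[(2S)-5-methyl-2-(prop-1-en-2-yl)hex-4-en-1-yl]-3-[(triethylsilyl)oxy]cyclohexan-1-one (epimers at C6 of the ring and at the oxirane carbon) | O=C1C(C[C@H](CC=C(C)C)C(C)=C)CC[C@H](O[Si](CC)(CC)CC)[C@]1(CC=C(C)C)C(C)(C)C(=C)C2CO2 | intermediate
21 | potassium enolate of 20 (C5=C9) | [K+].[O-]C1=C(C[C@H](CC=C(C)C)C(C)=C)CC[C@H](O[Si](CC)(CC)CC)[C@]1(CC=C(C)C)C(C)(C)C(=C)C2CO2 | intermediate (not isolated)
22 | (1S,2S,5R)-7-(2-hydroxyethylidene)-8,8-dimethyl-1-(3-methylbut-2-en-1-yl)-5-[(2S)-5-methyl-2-(prop-1-en-2-yl)hex-4-en-1-yl]-2-[(triethylsilyl)oxy]bicyclo[3.3.1]nonan-9-one (alkene geometry not defined) | C=C(C)[C@@H](CC=C(C)C)C[C@@]12CC(=CCO)C(C)(C)[C@@](CC=C(C)C)([C@@H](O[Si](CC)(CC)CC)CC1)C2=O | intermediate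
23 | (1S,2S,5R)-2-hydroxy-7-(2-hydroxyethylidene)-8,8-dimethyl-1-(3-methylbut-2-en-1-yl)-5-[(2S)-5-methyl-2-(prop-1-en-2-yl)hex-4-en-1-yl]bicyclo[3.3.1]nonan-9-one | C=C(C)[C@@H](CC=C(C)C)C[C@@]12CC(=CCO)C(C)(C)[C@@](CC=C(C)C)([C@@H](O)CC1)C2=O | intermediate
24 | 2-[(1S,5R)-8,8-dimethyl-1-(3-methylbut-2-en-1-yl)-5-[(2S)-5-methyl-2-(prop-1-en-2-yl)hex-4-en-1-yl]-2,9-dioxobicyclo[3.3.1]nonan-7-ylidene]acetaldehyde | C=C(C)[C@@H](CC=C(C)C)C[C@@]12CC(=CC=O)C(C)(C)[C@@](CC=C(C)C)(C(=O)CC1)C2=O | intermediate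
25 | 2-[(1S,5R,7S)-8,8-dimethyl-1-(3-methylbut-2-en-1-yl)-5-[(2S)-5-methyl-2-(prop-1-en-2-yl)hex-4-en-1-yl]-2,9-dioxobicyclo[3.3.1]nonan-7-yl]acetaldehyde (side chain endo) | C=C(C)[C@@H](CC=C(C)C)C[C@@]12C[C@@H](CC=O)C(C)(C)[C@@](CC=C(C)C)(C(=O)CC1)C2=O | intermediate
26 | (1S,5R,7R)-8,8-dimethyl-1,7-bis(3-methylbut-2-en-1-yl)-5-[(2S)-5-methyl-2-(prop-1-en-2-yl)hex-4-en-1-yl]bicyclo[3.3.1]nonane-2,9-dione | C=C(C)[C@@H](CC=C(C)C)C[C@@]12C[C@@H](CC=C(C)C)C(C)(C)[C@@](CC=C(C)C)(C(=O)CC1)C2=O | intermediate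
27 | lithium enolate of 26 (C2=C3) | C=C(C)[C@@H](CC=C(C)C)C[C@@]12C[C@@H](CC=C(C)C)C(C)(C)[C@@](CC=C(C)C)(C([O-])=CC1)C2=O.[Li+] | intermediate (not isolated)
28 | (1S,5R,7R)-8,8-dimethyl-1,7-bis(3-methylbut-2-en-1-yl)-5-[(2S)-5-methyl-2-(prop-1-en-2-yl)hex-4-en-1-yl]bicyclo[3.3.1]non-3-ene-2,9-dione | C=C(C)[C@@H](CC=C(C)C)C[C@@]12C[C@@H](CC=C(C)C)C(C)(C)[C@@](CC=C(C)C)(C(=O)C=C1)C2=O | intermediate
29 | (1S,5R,7R)-4-hydroxy-8,8-dimethyl-1,7-bis(3-methylbut-2-en-1-yl)-5-[(2S)-5-methyl-2-(prop-1-en-2-yl)hex-4-en-1-yl]bicyclo[3.3.1]non-3-ene-2,9-dione | C=C(C)[C@@H](CC=C(C)C)C[C@@]12C[C@@H](CC=C(C)C)C(C)(C)[C@@](CC=C(C)C)(C(=O)C=C1O)C2=O | intermediate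
30 | 3-acetoxybenzoic acid | CC(=O)Oc1cccc(c1)C(=O)O | starting material
31 | 3-acetoxybenzoyl analogue of the target (aryl acetate of 32) | C=C(C)[C@@H](CC=C(C)C)C[C@@]12C[C@@H](CC=C(C)C)C(C)(C)[C@@](CC=C(C)C)(C(=O)C(C(=O)c3cccc(OC(C)=O)c3)=C1O)C2=O | intermediate (not isolated)
32 | (1R,5R,7R)-4-hydroxy-3-(3-hydroxybenzoyl)-8,8-dimethyl-1,7-bis(3-methylbut-2-en-1-yl)-5-[(2S)-5-methyl-2-(prop-1-en-2-yl)hex-4-en-1-yl]bicyclo[3.3.1]non-3-ene-2,9-dione | C=C(C)[C@@H](CC=C(C)C)C[C@@]12C[C@@H](CC=C(C)C)C(C)(C)[C@@](CC=C(C)C)(C(=O)C(C(=O)c3cccc(O)c3)=C1O)C2=O | target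

**Totals and risks**

Total step count: 21. Longest linear sequence: 16 steps (steps 1, 2, 4–8 and 13–21).

Steps most likely to fail:

Step 13. Substitution at the β-branched primary carbon may be slow, so that elimination of the triflate or premature attack of the enolate on its own vinyl epoxide takes over. The fallback builds the C5–CH2 bond by an aldol sequence instead. It sets out from 11 and 17: oxidation of 17 with Dess–Martin periodinane should give (2R)-5-methyl-2-(prop-1-en-2-yl)hex-4-enal F1; addition of F1 to the lithium enolate of 11 at −78 °C should give the β-hydroxy ketone F2; dehydration with the Burgess reagent under neutral conditions, which spare the γ-stereocentre, should give the 2-alkylidene ketone F3; 1,4-reduction of F3 with K[HB(s-Bu)3] at −78 °C and protonation return to 20.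

Step 14. The enolate may be allylated on oxygen or at the substituted allyl terminus, or the π-allyl alkoxide may decay before the hindered enolate carbon attacks. The fallback replaces the palladium-mediated closure by a direct enolate alkylation. It sets out from 20: conjugate opening of the vinyl epoxide with MgBr2·OEt2 should give the primary allylic bromide F4, and KN(SiMe3)2 (2 equiv, THF, −78 → 0 °C) should then close ring B by intramolecular SN2 attack of C5 on the allylic CH2Br, returning to 22.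

Step 20. Under the warm acidic oxidising conditions a prenyl group may cyclise onto the newly formed enol, or allylic positions may be oxidised. The fallback installs the C4 oxygen in two neutral or basic operations. It sets out from 28: nucleophilic epoxidation of the enone (t-BuOOH, DBU, CH2Cl2) should give the 3,4-epoxy ketone F5, and isomerisation of F5 with Pd(PPh3)4 and 1,2-bis(diphenylphosphino)ethane in toluene should give the β-diketone, returning to 29.

**Further compounds**

F1 | step 13 | (2R)-5-methyl-2-(prop-1-en-2-yl)hex-4-enal | C=C(C)[C@@H](CC=C(C)C)C=O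
F2 | step 13 | aldol adduct of 11 with F1 (C5 carries the CH(OH) lavandulyl unit) | O=C1C(C(O)[C@H](CC=C(C)C)C(C)=C)CC[C@H](O[Si](CC)(CC)CC)[C@]1(CC=C(C)C)C(C)(C)C(=C)C2CO2
F3 | step 13 | 2-alkylidene ketone from dehydration of F2 | O=C1C(=C[C@H](CC=C(C)C)C(C)=C)CC[C@H](O[Si](CC)(CC)CC)[C@]1(CC=C(C)C)C(C)(C)C(=C)C2CO2
F4 | step 14 | primary allylic bromide from opening of the vinyl epoxide of 20 | O=C1C(C[C@H](CC=C(C)C)C(C)=C)CC[C@H](O[Si](CC)(CC)CC)[C@]1(CC=C(C)C)C(C)(C)C(CBr)=CCO
F5 | step 20 | 3,4-epoxide of enone 28 | C=C(C)[C@@H](CC=C(C)C)C[C@@]12C[C@@H](CC=C(C)C)C(C)(C)[C@@](CC=C(C)C)(C(=O)C3OC13)C2=O
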